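**Plan**

- Numbering: the upper flavan has rings A (benzo), C (pyran) and B (2-aryl) with atoms O1 to C8a; the lower flavan has rings D, F and E with primed atoms. The retrosynthesis cuts, in order: the O-benzyl and O-silyl bonds; O1'–C2' (ring F), leaving a carboxyl group on C2'; C2'–C3' (aldol); C4a'–C4' (Claisen shift); C4–C6' (Friedel–Crafts).
- Enabling feature: O1' is para to C6' on ring D, and the two ring D carbons ortho to O1' (the future C4a' and C8') are equivalent until the side chain is attached, so only the 4→6 isomer can arise. C2' is benzylic to the electron-rich ring E, so anodic loss of CO2 from a C2' carboxylate leaves a cation that the O1' phenol captures.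
- Forward order: rings A, C and B come intact from (+)-gallocatechin. Ring D (from phloroglucinol) is joined at C4. C4' and C3' are added by O-allylation, Claisen shift and alkene cleavage. C2' with ring E (from tri-O-benzylgallic acid) is added by an aldol reaction. Ring F is closed last, then the protecting groups are removed.
- Stereochemistry: C2 and C3 come from gallocatechin; C4 from addition anti to the C3 benzyloxy group; C3' from an (R)-4-benzyloxazolidinone syn-aldol; C2' from the ring closure, trans to the C3' silyl ether (the aldol-derived C2' centre is erased).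

Key step: step 16

Assumption: 3,4,5-tris(benzyloxy)benzoic acid (the tri-O-benzyl ether of gallic acid) is bought as such, and the C4 configuration drawn for the two 4-(2-ethoxyethoxy) intermediates is the one expected by analogy; it is lost on ionisation and does not affect the outcome.

Shorthand in names: TBP = 3,4,5-tris(benzyloxy)phenyl. U = the (2R,3S)-3,5,7-tris(benzyloxy)-2-TBP-chroman-4-yl group, bonded through C4 on the α face (3,4-trans, cis to the C2 aryl group).

**Route**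

Step 1
Reactants: 1 (+)-gallocatechin
Product: 2 (2R,3S)-5,7-bis(benzyloxy)-2-TBP-chroman-3-ol (penta-O-benzylgallocatechin)
Conditions: BnBr, K2CO3, DMF, 0 °C → rt, argon
Reagents that add atoms: benzyl bromide, BrCc1ccccc1
Why: Williamson etherification under carbonate alkylates the five phenols but not the secondary C3 alcohol, and the two stereocentres are not touched.

Step 2
Reactants: 2 penta-O-benzylgallocatechin
Product: 3 (2R,3S,4S)-5,7-bis(benzyloxy)-4-(2-ethoxyethoxy)-2-TBP-chroman-3-ol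
Conditions: DDQ, 2-ethoxyethanol, CH2Cl2, rt
Reagents that add atoms: 2-ethoxyethanol, CCOCCO
Why: DDQ-mediated benzylic oxidation removes hydride from C4, the position activated by the two ring A oxygens, and the alcohol traps the cation, as is well established for O-benzylated flavan-3-ols with a free 3-hydroxyl.

Step 3
Reactants: 3 4-(2-ethoxyethoxy)flavan-3-ol
Product: 4 (2R,3S,4S)-3,5,7-tris(benzyloxy)-4-(2-ethoxyethoxy)-2-TBP-chromane
Conditions: NaH, BnBr, Bu4NI (cat.), DMF, 0 °C → rt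
Reagents that add atoms: benzyl bromide, BrCc1ccccc1
Why: Williamson etherification of the secondary alkoxide installs the last benzyl group at the unhindered monomer stage, the C4 ether being inert to base.

Step 4
Reactants: 5 phloroglucinol
Product: 6 5-(triisopropylsilyloxy)benzene-1,3-diol
Conditions: 5 (3 equiv), TIPSCl (1 equiv), imidazole, DMF, 0 °C → rt
Reagents that add atoms: chlorotriisopropylsilane, CC(C)[Si](Cl)(C(C)C)C(C)C
Why: Silylation of a symmetric triol used in excess should give mainly the mono-ether, and the excess water-soluble triol is washed out.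

Step 5
Reactants: 4 C4 electrophile; 6 5-(triisopropylsilyloxy)benzene-1,3-diol
Product: 7 2-U-5-(triisopropylsilyloxy)benzene-1,3-diol
Conditions: 6 (3 equiv), TMSOTf (0.3 equiv), CH2Cl2, −78 → −40 °C; Et3N quench
Reagents that add atoms: none
Why: Friedel–Crafts alkylation through the C4 cation (stabilised by the 5,7-dioxygenated ring A) should occur at the carbon between the two free hydroxyls, the only position not shielded by the bulky silyl ether, and anti to the C3 benzyloxy group, which sets C4 as 3,4-trans as is usual for 2,3-trans flavan-4-yl cations.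

Step 6
Reactants: 7 ring D diol
Product: 8 1,3-bis(benzyloxy)-2-U-5-(triisopropylsilyloxy)benzene
Conditions: BnBr, K2CO3, Bu4NI (cat.), DMF, rt
Reagents that add atoms: benzyl bromide, BrCc1ccccc1
Why: Williamson etherification with carbonate is mild enough to leave the aryl triisopropylsilyl ether in place, so the para oxygen stays distinguished from the two ortho oxygens.

Step 7
Reactants: 8 ring D silyl ether
Product: 10 5-(allyloxy)-1,3-bis(benzyloxy)-2-U-benzene, via caesium phenoxide 9 (not isolated)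
Conditions: CsF, allyl bromide, DMF, rt
Reagents that add atoms: allyl bromide, C=CCBr
Why: Fluoride cleaves the aryl Si–O bond and the phenoxide set free is O-allylated in the same flask (desilylation followed by Williamson etherification).

Step 8
Reactants: 10 aryl allyl ether
Product: 12 2-allyl-3,5-bis(benzyloxy)-4-U-phenyl acetate, via allylphenol 11 (not isolated)
Conditions: PhNEt2, 190 °C; then Ac2O, DMAP, rt
Reagents that add atoms: acetic anhydride, CC(=O)OC(C)=O
Why: The aromatic Claisen rearrangement delivers the allyl group to either of the two equivalent ortho carbons, so a single constitution results, and the phenol is acetylated at once so that the later aldehyde cannot close to a lactol.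

Step 9
Reactants: 12 allyl aryl acetate
Product: 14 3,5-bis(benzyloxy)-2-(2-oxoethyl)-4-U-phenyl acetate, via vicinal diol 13 (not isolated)
Conditions: OsO4 (cat.), NaIO4, 2,6-lutidine, 1,4-dioxane/H2O, rt
Reagents that add atoms: osmium tetroxide, O=[Os](=O)(=O)=O (delivers the aldehyde oxygen); sodium periodate, [Na+].[O-]I(=O)(=O)=O (restores OsO4 and cleaves the diol)
Why: Lemieux–Johnson oxidation cleaves the terminal alkene without the ozone that would attack the electron-rich rings, and lutidine suppresses over-oxidation.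

Step 10
Reactants: 15 3,4,5-tris(benzyloxy)benzoic acid
Product: 17 2-diazo-1-TBP-ethanone, via acid chloride 16 (not isolated)
Conditions: (COCl)2, DMF (cat.), CH2Cl2, 0 °C → rt; evaporate; TMSCHN2, MeCN/THF, 0 °C → rt
Reagents that add atoms: (trimethylsilyl)diazomethane, C[Si](C)(C)C=[N+]=[N-]
Why: This is the first stage of the Arndt–Eistert homologation, in which the acyl chloride acylates the diazoalkane carbon and chloride removes the silyl group.

Step 11
Reactants: 17 diazoketone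
Product: 19 2-TBP-acetic acid, via arylketene 18 (not isolated)
Conditions: PhCO2Ag (cat.), Et3N, THF/H2O, rt, dark
Reagents that add atoms: water, O
Why: Silver-promoted Wolff rearrangement expels N2 with 1,2-aryl shift to the ketene, which water converts into the homologous acid.

Step 12
Reactants: 19 2-TBP-acetic acid; 20 (R)-4-benzyl-2-oxazolidinone
Product: 22 (R)-4-benzyl-3-(2-TBP-acetyl)oxazolidin-2-one, via mixed pivalic anhydride 21 (not isolated)
Conditions: PivCl, Et3N, THF, −20 °C; then LiCl, 20, rt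
Reagents that add atoms: none
Why: N-acylation through the mixed anhydride is the standard way to load an arylacetic acid onto an oxazolidinone, the nucleophile attacking the less hindered carbonyl.

Step 13
Reactants: 22 arylacetyl imide; 14 arylacetaldehyde
Product: 24 (R)-4-benzyl-3-[(2R,3S)-4-(6-acetoxy-2,4-bis(benzyloxy)-3-U-phenyl)-3-hydroxy-2-TBP-butanoyl]oxazolidin-2-one, via dibutylboron enolate 23 (not isolated)
Conditions: 22 (1.5 equiv), Bu2BOTf, iPr2NEt, CH2Cl2, −78 → 0 °C; 14, −78 → −20 °C; pH 7 buffer, MeOH, H2O2, 0 °C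
Reagents that add atoms: none
Why: In the Evans syn-aldol reaction the Z boron enolate reacts through a closed Zimmerman–Traxler chair on the face away from the auxiliary benzyl group, which with the (R)-auxiliary sets C3' as S (and C2' as R).

Step 14
Reactants: 24 aldol adduct
Product: 25 (R)-4-benzyl-3-[(2R,3S)-4-(6-acetoxy-2,4-bis(benzyloxy)-3-U-phenyl)-3-(tert-butyldimethylsilyloxy)-2-TBP-butanoyl]oxazolidin-2-one
Conditions: TBSOTf, 2,6-lutidine, CH2Cl2, −78 → 0 °C
Reagents that add atoms: tert-butyldimethylsilyl triflate, CC(C)(C)[Si](C)(C)OS(=O)(=O)C(F)(F)F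
Why: Silylation with the silyl triflate and a hindered base protects the aldol hydroxyl without retro-aldol cleavage and leaves C3' with a non-nucleophilic, bulky oxygen substituent.

Step 15
Reactants: 25 silylated imide
Product: 27 (2R,3S)-4-[2,4-bis(benzyloxy)-6-hydroxy-3-U-phenyl]-3-(tert-butyldimethylsilyloxy)-2-TBP-butanoic acid (seco acid), via peroxy acid 26 (not isolated)
Conditions: LiOH, H2O2, THF/H2O, 0 °C → rt; Na2SO3; 0.5 M HCl to pH 4
Reagents that add atoms: hydrogen peroxide, OO (as LiOOH it supplies the hydroxyl oxygen of the carboxyl group)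
Why: Hydroperoxide attacks the exocyclic imide carbonyl (standard Evans auxiliary hydrolysis) and perhydrolyses the aryl acetate in the same flask, sulfite then reducing the percarboxylates, so the acid and the O1' phenol are unmasked together while the silyl and benzyl ethers stay.

Step 16
Reactants: 27 seco acid
Product: 28 (2R,3S)-5,7-bis(benzyloxy)-3-(tert-butyldimethylsilyloxy)-6-U-2-TBP-chromane
Conditions: graphite anode, Pt cathode, undivided cell, constant current (about 2.5 F/mol), 2,4,6-collidine (3 equiv), Bu4NPF6 (0.1 M), (CF3)2CHOH/CH2Cl2 1:4, 3 Å molecular sieves, 5 mM, rt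
Reagents that add atoms: none
Why: Collidine converts 27 into its carboxylate, whose one-electron oxidation at graphite is coupled to irreversible loss of CO2, and the resulting C2' benzylic radical is oxidised at once to a cation stabilised by the trialkoxyphenyl ring E and by the fluorinated alcohol. The closest known reaction type is the non-Kolbe (Hofer–Moest) anodic decarboxylative etherification of α-aryl carboxylic acids, in which an oxygen nucleophile captures the electrogenerated benzylic cation, used here in intramolecular form. Ring F closes by attack of the ring D phenol oxygen O1' on the planar C2' cation, a 6-exo-trig-type O-alkylation through a half-chair transition state. The new C2' stereocentre is controlled by the resident C3' centre: the closure that places the ring E aryl group and the silyloxy group both pseudo-equatorial leads to the 2',3'-trans (2'R,3'S) flavan, and the aldol-derived configuration at C2' no longer matters. The step needs oxidation of the carboxylate in the presence of a free phenol and four alkoxy-substituted arenes, and capture by O1' alone; the first is secured because only the carboxylate is deprotonated by collidine and has an irreversible follow-up reaction, the second because every other oxygen is benzylated or silylated and high dilution disfavours intermolecular capture by the electron-rich rings.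

Step 17
Reactants: 28 silylated undecabenzyl dimer
Product: 29 (2R,3S)-5,7-bis(benzyloxy)-6-U-2-TBP-chroman-3-ol
Conditions: TBAF, AcOH (1:1), THF, rt → 40 °C
Reagents that add atoms: none
Why: Fluoride-induced desilylation, buffered with acetic acid, frees the C3' hydroxyl without disturbing the benzyl ethers or the interflavan bond.

Step 18
Reactants: 29 undeca-O-benzyl dimer
Product: 30 target
Conditions: H2 (1 atm), Pd(OH)2/C, THF/MeOH/H2O, rt; filter; freeze-dry under argon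
Reagents that add atoms: none
Why: Catalytic hydrogenolysis removes the eleven benzyl ethers under neutral conditions, the benzylic C2–O1 ring bonds being cleaved far more slowly and the acid-sensitive C4–C6' bond being left alone.

**Compound list**

1 | (+)-gallocatechin, (2R,3S)-2-(3,4,5-trihydroxyphenyl)chromane-3,5,7-triol | O[C@H]1Cc2c(O)cc(O)cc2O[C@@H]1c1cc(O)c(O)c(O)c1 | starting material
2 | (2R,3S)-5,7-bis(benzyloxy)-2-TBP-chroman-3-ol | c1ccccc1COc1cc(OCc2ccccc2)c2c(c1)O[C@H](c1cc(OCc3ccccc3)c(OCc3ccccc3)c(OCc3ccccc3)c1)[C@@H](O)C2 | intermediate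
3 | (2R,3S,4S)-5,7-bis(benzyloxy)-4-(2-ethoxyethoxy)-2-TBP-chroman-3-ol | c1ccccc1COc1cc(OCc2ccccc2)c2c(c1)O[C@H](c1cc(OCc3ccccc3)c(OCc3ccccc3)c(OCc3ccccc3)c1)[C@@H](O)[C@H]2OCCOCC | intermediate
4 | (2R,3S,4S)-3,5,7-tris(benzyloxy)-4-(2-ethoxyethoxy)-2-TBP-chromane | c1ccccc1COc1cc(OCc2ccccc2)c2c(c1)O[C@H](c1cc(OCc3ccccc3)c(OCc3ccccc3)c(OCc3ccccc3)c1)[C@@H](OCc1ccccc1)[C@H]2OCCOCC | intermediate
5 | phloroglucinol (benzene-1,3,5-triol) | Oc1cc(O)cc(O)c1 | starting material
6 | 5-(triisopropylsilyloxy)benzene-1,3-diol | Oc1cc(O)cc(O[Si](C(C)C)(C(C)C)C(C)C)c1 | intermediate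
7 | 2-U-5-(triisopropylsilyloxy)benzene-1,3-diol (3,4-trans adduct) | c1ccccc1COc1cc(OCc2ccccc2)c2c(c1)O[C@H](c1cc(OCc3ccccc3)c(OCc3ccccc3)c(OCc3ccccc3)c1)[C@@H](OCc1ccccc1)[C@@H]2c1c(O)cc(O[Si](C(C)C)(C(C)C)C(C)C)cc1O | intermediate
8 | 1,3-bis(benzyloxy)-2-U-5-(triisopropylsilyloxy)benzene | c1ccccc1COc1cc(OCc2ccccc2)c2c(c1)O[C@H](c1cc(OCc3ccccc3)c(OCc3ccccc3)c(OCc3ccccc3)c1)[C@@H](OCc1ccccc1)[C@@H]2c1c(OCc2ccccc2)cc(O[Si](C(C)C)(C(C)C)C(C)C)cc1OCc1ccccc1 | intermediate
9 | caesium 3,5-bis(benzyloxy)-4-U-phenoxide (formed in the flask) | c1ccccc1COc1cc(OCc2ccccc2)c2c(c1)O[C@H](c1cc(OCc3ccccc3)c(OCc3ccccc3)c(OCc3ccccc3)c1)[C@@H](OCc1ccccc1)[C@@H]2c1c(OCc2ccccc2)cc([O-])cc1OCc1ccccc1.[Cs+] | intermediate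
10 | 5-(allyloxy)-1,3-bis(benzyloxy)-2-U-benzene | c1ccccc1COc1cc(OCc2ccccc2)c2c(c1)O[C@H](c1cc(OCc3ccccc3)c(OCc3ccccc3)c(OCc3ccccc3)c1)[C@@H](OCc1ccccc1)[C@@H]2c1c(OCc2ccccc2)cc(OCC=C)cc1OCc1ccccc1 | intermediate
11 | 2-allyl-3,5-bis(benzyloxy)-4-U-phenol (formed in the flask) | c1ccccc1COc1cc(OCc2ccccc2)c2c(c1)O[C@H](c1cc(OCc3ccccc3)c(OCc3ccccc3)c(OCc3ccccc3)c1)[C@@H](OCc1ccccc1)[C@@H]2c1c(OCc2ccccc2)cc(O)c(CC=C)c1OCc1ccccc1 | intermediate
12 | 2-allyl-3,5-bis(benzyloxy)-4-U-phenyl acetate | c1ccccc1COc1cc(OCc2ccccc2)c2c(c1)O[C@H](c1cc(OCc3ccccc3)c(OCc3ccccc3)c(OCc3ccccc3)c1)[C@@H](OCc1ccccc1)[C@@H]2c1c(OCc2ccccc2)cc(OC(C)=O)c(CC=C)c1OCc1ccccc1 | intermediate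
13 | 3,5-bis(benzyloxy)-2-(2,3-dihydroxypropyl)-4-U-phenyl acetate (both carbinol epimers, formed in the flask) | c1ccccc1COc1cc(OCc2ccccc2)c2c(c1)O[C@H](c1cc(OCc3ccccc3)c(OCc3ccccc3)c(OCc3ccccc3)c1)[C@@H](OCc1ccccc1)[C@@H]2c1c(OCc2ccccc2)cc(OC(C)=O)c(CC(O)CO)c1OCc1ccccc1 | intermediate
14 | 3,5-bis(benzyloxy)-2-(2-oxoethyl)-4-U-phenyl acetate | c1ccccc1COc1cc(OCc2ccccc2)c2c(c1)O[C@H](c1cc(OCc3ccccc3)c(OCc3ccccc3)c(OCc3ccccc3)c1)[C@@H](OCc1ccccc1)[C@@H]2c1c(OCc2ccccc2)cc(OC(C)=O)c(CC=O)c1OCc1ccccc1 | intermediate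
15 | 3,4,5-tris(benzyloxy)benzoic acid | OC(=O)c1cc(OCc2ccccc2)c(OCc2ccccc2)c(OCc2ccccc2)c1 | starting material
16 | 3,4,5-tris(benzyloxy)benzoyl chloride (formed in the flask) | ClC(=O)c1cc(OCc2ccccc2)c(OCc2ccccc2)c(OCc2ccccc2)c1 | intermediate
17 | 2-diazo-1-TBP-ethanone | [N-]=[N+]=CC(=O)c1cc(OCc2ccccc2)c(OCc2ccccc2)c(OCc2ccccc2)c1 | intermediate
18 | TBP-ketene (formed in the flask) | O=C=Cc1cc(OCc2ccccc2)c(OCc2ccccc2)c(OCc2ccccc2)c1 | intermediate
19 | 2-TBP-acetic acid | OC(=O)Cc1cc(OCc2ccccc2)c(OCc2ccccc2)c(OCc2ccccc2)c1 | intermediate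
20 | (R)-4-benzyl-2-oxazolidinone | O=C1N[C@H](Cc2ccccc2)CO1 | starting material
21 | pivalic 2-TBP-acetic anhydride (formed in the flask) | CC(C)(C)C(=O)OC(=O)Cc1cc(OCc2ccccc2)c(OCc2ccccc2)c(OCc2ccccc2)c1 | intermediate
22 | (R)-4-benzyl-3-(2-TBP-acetyl)oxazolidin-2-one | O=C(Cc1cc(OCc2ccccc2)c(OCc2ccccc2)c(OCc2ccccc2)c1)N1[C@H](Cc2ccccc2)COC1=O | intermediate
23 | Z dibutylboron enolate of 22 (formed in the flask) | CCCCB(CCCC)O/C(=C\c1cc(OCc2ccccc2)c(OCc2ccccc2)c(OCc2ccccc2)c1)N1[C@H](Cc2ccccc2)COC1=O | intermediate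
24 | (R)-4-benzyl-3-[(2R,3S)-4-(6-acetoxy-2,4-bis(benzyloxy)-3-U-phenyl)-3-hydroxy-2-TBP-butanoyl]oxazolidin-2-one | c1ccccc1COc1cc(OCc2ccccc2)c2c(c1)O[C@H](c1cc(OCc3ccccc3)c(OCc3ccccc3)c(OCc3ccccc3)c1)[C@@H](OCc1ccccc1)[C@@H]2c1c(OCc2ccccc2)cc(OC(C)=O)c(c1OCc1ccccc1)C[C@H](O)[C@@H](c1cc(OCc2ccccc2)c(OCc2ccccc2)c(OCc2ccccc2)c1)C(=O)N1[C@H](Cc2ccccc2)COC1=O | intermediate
25 | (R)-4-benzyl-3-[(2R,3S)-4-(6-acetoxy-2,4-bis(benzyloxy)-3-U-phenyl)-3-(tert-butyldimethylsilyloxy)-2-TBP-butanoyl]oxazolidin-2-one | c1ccccc1COc1cc(OCc2ccccc2)c2c(c1)O[C@H](c1cc(OCc3ccccc3)c(OCc3ccccc3)c(OCc3ccccc3)c1)[C@@H](OCc1ccccc1)[C@@H]2c1c(OCc2ccccc2)cc(OC(C)=O)c(c1OCc1ccccc1)C[C@H](O[Si](C)(C)C(C)(C)C)[C@@H](c1cc(OCc2ccccc2)c(OCc2ccccc2)c(OCc2ccccc2)c1)C(=O)N1[C@H](Cc2ccccc2)COC1=O | intermediate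
26 | (2R,3S)-4-[2,4-bis(benzyloxy)-6-hydroxy-3-U-phenyl]-3-(tert-butyldimethylsilyloxy)-2-TBP-butaneperoxoic acid (lithium salt in the flask) | c1ccccc1COc1cc(OCc2ccccc2)c2c(c1)O[C@H](c1cc(OCc3ccccc3)c(OCc3ccccc3)c(OCc3ccccc3)c1)[C@@H](OCc1ccccc1)[C@@H]2c1c(OCc2ccccc2)cc(O)c(c1OCc1ccccc1)C[C@H](O[Si](C)(C)C(C)(C)C)[C@@H](c1cc(OCc2ccccc2)c(OCc2ccccc2)c(OCc2ccccc2)c1)C(=O)OO | intermediate
27 | (2R,3S)-4-[2,4-bis(benzyloxy)-6-hydroxy-3-U-phenyl]-3-(tert-butyldimethylsilyloxy)-2-TBP-butanoic acid (seco acid) | c1ccccc1COc1cc(OCc2ccccc2)c2c(c1)O[C@H](c1cc(OCc3ccccc3)c(OCc3ccccc3)c(OCc3ccccc3)c1)[C@@H](OCc1ccccc1)[C@@H]2c1c(OCc2ccccc2)cc(O)c(c1OCc1ccccc1)C[C@H](O[Si](C)(C)C(C)(C)C)[C@@H](c1cc(OCc2ccccc2)c(OCc2ccccc2)c(OCc2ccccc2)c1)C(O)=O | intermediate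
28 | (2R,3S)-5,7-bis(benzyloxy)-3-(tert-butyldimethylsilyloxy)-6-U-2-TBP-chromane | c1ccccc1COc1cc(OCc2ccccc2)c2c(c1)O[C@H](c1cc(OCc3ccccc3)c(OCc3ccccc3)c(OCc3ccccc3)c1)[C@@H](OCc1ccccc1)[C@@H]2c1c(OCc2ccccc2)cc2c(c1OCc1ccccc1)C[C@H](O[Si](C)(C)C(C)(C)C)[C@@H](c1cc(OCc3ccccc3)c(OCc3ccccc3)c(OCc3ccccc3)c1)O2 | intermediate
29 | (2R,3S)-5,7-bis(benzyloxy)-6-U-2-TBP-chroman-3-ol | c1ccccc1COc1cc(OCc2ccccc2)c2c(c1)O[C@H](c1cc(OCc3ccccc3)c(OCc3ccccc3)c(OCc3ccccc3)c1)[C@@H](OCc1ccccc1)[C@@H]2c1c(OCc2ccccc2)cc2c(c1OCc1ccccc1)C[C@H](O)[C@@H](c1cc(OCc3ccccc3)c(OCc3ccccc3)c(OCc3ccccc3)c1)O2 | intermediate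
30 | target, both units (2R,3S), C4 aryl trans to O3 | Oc1cc(O)c2c(c1)O[C@H](c1cc(O)c(O)c(O)c1)[C@@H](O)[C@@H]2c1c(O)cc2c(c1O)C[C@H](O)[C@@H](c1cc(O)c(O)c(O)c1)O2 | target

**Count and risks**

Total step count: 18. Longest linear sequence: 14 steps (steps 1–3, 5–9 and 13–18).

The three steps most likely to fail:

1. Step 16. The free ring D phenol and the alkoxy-substituted arenes may be oxidised at the anode in competition with the carboxylate, so that material is lost to phenol-derived radicals and the electrode is passivated before CO2 is expelled. The fallback sets out from 27 and returns at 28; it generates the same C2' cation without an anode. Coupling of 27 with N-hydroxyphthalimide (DIC, CH2Cl2, 0 °C) should give the redox-active 1,3-dioxoisoindolin-2-yl ester F1, since the N-hydroxy imide is acylated far more readily than the hindered phenol. Irradiation of F1 with blue light and an organic N-aryl phenothiazine photocatalyst (CH2Cl2/MeCN, collidine) should cause reductive fragmentation to the C2' radical. The photocatalyst radical cation oxidises that radical to the benzylic cation (radical–polar crossover decarboxylative etherification), and O1' closes ring F to give 28.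

2. Step 5. Facial selectivity at C4 may be poor, the nucleophile also adding syn to the non-participating C3 benzyloxy group and giving the 3,4-cis adduct. The fallback sets out from 3 and returns at 10; it uses neighbouring-group participation. Acetylation of 3 (Ac2O, pyridine, DMAP) gives (2R,3S,4S)-5,7-bis(benzyloxy)-4-(2-ethoxyethoxy)-2-TBP-chroman-3-yl acetate F2. Under the TMSOTf conditions of step 5 the acetate carbonyl closes onto the β face of the C4 cation, and 6 can open the dioxolanium ion only from the α face, giving the 3,4-trans 3-O-acetyl adduct F3. BnBr/K2CO3 then gives the ring D dibenzyl ether F4, and CsF/allyl bromide gives the 3-O-acetyl allyl ether F5. Powdered KOH with BnBr and Bu4NI in DMSO exchanges the acetate for a benzyl ether in one pot and arrives at 10.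

3. Step 13. The arylacetaldehyde 14 may enolise and self-condense under the enolate conditions, or the α-aryl aldol may undergo retro-aldol cleavage on work-up, so that little adduct is obtained. The fallback sets out from 14 (with the ester partner made from 19) and returns at 28; it sets C3' by reduction instead of by an aldol reaction. Esterification of 19 (TMSCHN2, MeOH/toluene) gives methyl 2-TBP-acetate F6. Its lithium enolate (LDA, THF, −78 °C) adds quickly and irreversibly to 14 to give the β-hydroxy ester F7 as a mixture of isomers. Dess–Martin periodinane gives the β-keto ester F8. Noyori asymmetric hydrogenation (RuCl2[(S)-BINAP], H2, MeOH/CH2Cl2, conditions that leave benzyl ethers alone), with equilibration of the labile C2' centre, should give the (3S)-hydroxy ester F9. TBSOTf/2,6-lutidine gives the silyl ether F10. LiOH in THF/MeOH/H2O cleaves the methyl ester and the aryl acetate to the seco acid F11 (27 together with its C2' epimer). Because step 16 erases C2', this mixture is electrolysed under the step 16 conditions to give 28.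

**Further compounds**

F1 | step 16 | 1,3-dioxoisoindolin-2-yl (2R,3S)-4-[2,4-bis(benzyloxy)-6-hydroxy-3-U-phenyl]-3-(tert-butyldimethylsilyloxy)-2-TBP-butanoate | c1ccccc1COc1cc(OCc2ccccc2)c2c(c1)O[C@H](c1cc(OCc3ccccc3)c(OCc3ccccc3)c(OCc3ccccc3)c1)[C@@H](OCc1ccccc1)[C@@H]2c1c(OCc2ccccc2)cc(O)c(c1OCc1ccccc1)C[C@H](O[Si](C)(C)C(C)(C)C)[C@@H](c1cc(OCc2ccccc2)c(OCc2ccccc2)c(OCc2ccccc2)c1)C(=O)ON1C(=O)c2ccccc2C1=O
F2 | step 5 | (2R,3S,4S)-5,7-bis(benzyloxy)-4-(2-ethoxyethoxy)-2-TBP-chroman-3-yl acetate | c1ccccc1COc1cc(OCc2ccccc2)c2c(c1)O[C@H](c1cc(OCc3ccccc3)c(OCc3ccccc3)c(OCc3ccccc3)c1)[C@@H](OC(C)=O)[C@H]2OCCOCC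
F3 | step 5 | 3-O-acetyl analogue of 7 (acetate in place of the C3 benzyl ether of U) | c1ccccc1COc1cc(OCc2ccccc2)c2c(c1)O[C@H](c1cc(OCc3ccccc3)c(OCc3ccccc3)c(OCc3ccccc3)c1)[C@@H](OC(C)=O)[C@@H]2c1c(O)cc(O[Si](C(C)C)(C(C)C)C(C)C)cc1O
F4 | step 5 | 3-O-acetyl analogue of 8 | c1ccccc1COc1cc(OCc2ccccc2)c2c(c1)O[C@H](c1cc(OCc3ccccc3)c(OCc3ccccc3)c(OCc3ccccc3)c1)[C@@H](OC(C)=O)[C@@H]2c1c(OCc2ccccc2)cc(O[Si](C(C)C)(C(C)C)C(C)C)cc1OCc1ccccc1
F5 | step 5 | 3-O-acetyl analogue of 10 | c1ccccc1COc1cc(OCc2ccccc2)c2c(c1)O[C@H](c1cc(OCc3ccccc3)c(OCc3ccccc3)c(OCc3ccccc3)c1)[C@@H](OC(C)=O)[C@@H]2c1c(OCc2ccccc2)cc(OCC=C)cc1OCc1ccccc1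
F6 | step 13 | methyl 2-TBP-acetate | COC(=O)Cc1cc(OCc2ccccc2)c(OCc2ccccc2)c(OCc2ccccc2)c1
F7 | step 13 | methyl 4-[6-acetoxy-2,4-bis(benzyloxy)-3-U-phenyl]-3-hydroxy-2-TBP-butanoate (isomer mixture at C2 and C3) | c1ccccc1COc1cc(OCc2ccccc2)c2c(c1)O[C@H](c1cc(OCc3ccccc3)c(OCc3ccccc3)c(OCc3ccccc3)c1)[C@@H](OCc1ccccc1)[C@@H]2c1c(OCc2ccccc2)cc(OC(C)=O)c(c1OCc1ccccc1)CC(O)C(c1cc(OCc2ccccc2)c(OCc2ccccc2)c(OCc2ccccc2)c1)C(=O)OC
F8 | step 13 | methyl 4-[6-acetoxy-2,4-bis(benzyloxy)-3-U-phenyl]-3-oxo-2-TBP-butanoate | c1ccccc1COc1cc(OCc2ccccc2)c2c(c1)O[C@H](c1cc(OCc3ccccc3)c(OCc3ccccc3)c(OCc3ccccc3)c1)[C@@H](OCc1ccccc1)[C@@H]2c1c(OCc2ccccc2)cc(OC(C)=O)c(c1OCc1ccccc1)CC(=O)C(c1cc(OCc2ccccc2)c(OCc2ccccc2)c(OCc2ccccc2)c1)C(=O)OC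
F9 | step 13 | methyl (3S)-4-[6-acetoxy-2,4-bis(benzyloxy)-3-U-phenyl]-3-hydroxy-2-TBP-butanoate (C2 unassigned) | c1ccccc1COc1cc(OCc2ccccc2)c2c(c1)O[C@H](c1cc(OCc3ccccc3)c(OCc3ccccc3)c(OCc3ccccc3)c1)[C@@H](OCc1ccccc1)[C@@H]2c1c(OCc2ccccc2)cc(OC(C)=O)c(c1OCc1ccccc1)C[C@H](O)C(c1cc(OCc2ccccc2)c(OCc2ccccc2)c(OCc2ccccc2)c1)C(=O)OC
F10 | step 13 | methyl (3S)-4-[6-acetoxy-2,4-bis(benzyloxy)-3-U-phenyl]-3-(tert-butyldimethylsilyloxy)-2-TBP-butanoate (C2 unassigned) | c1ccccc1COc1cc(OCc2ccccc2)c2c(c1)O[C@H](c1cc(OCc3ccccc3)c(OCc3ccccc3)c(OCc3ccccc3)c1)[C@@H](OCc1ccccc1)[C@@H]2c1c(OCc2ccccc2)cc(OC(C)=O)c(c1OCc1ccccc1)C[C@H](O[Si](C)(C)C(C)(C)C)C(c1cc(OCc2ccccc2)c(OCc2ccccc2)c(OCc2ccccc2)c1)C(=O)OC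
F11 | step 13 | (3S)-4-[2,4-bis(benzyloxy)-6-hydroxy-3-U-phenyl]-3-(tert-butyldimethylsilyloxy)-2-TBP-butanoic acid (27 and its C2 epimer) | c1ccccc1COc1cc(OCc2ccccc2)c2c(c1)O[C@H](c1cc(OCc3ccccc3)c(OCc3ccccc3)c(OCc3ccccc3)c1)[C@@H](OCc1ccccc1)[C@@H]2c1c(OCc2ccccc2)cc(O)c(c1OCc1ccccc1)C[C@H](O[Si](C)(C)C(C)(C)C)C(c1cc(OCc2ccccc2)c(OCc2ccccc2)c(OCc2ccccc2)c1)C(O)=O
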